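**Plan**

- The target is (3R)-5'-geranyl-2',4',7-trihydroxyisoflavanone. Retrosynthesis removes three silyl ethers, then cuts C2–C3 of ring C, then the diazo group, then the bond from the benzylic carbon to ring B, and last the geranyl–ring B bond.
- The enabling feature: C2 is an isolated CH2 between O1 and C3, so it can be carried as the methyl of a ring A methyl ether. C3 sits between ring B and the C4 ketone, so it can be a donor/acceptor carbene centre.
- Forward, ring B is made from 4,6-dibromoresorcinol (silylation, mono-lithiation, copper-mediated geranylation). It is joined to silylated 4-hydroxy-2-methoxyacetophenone by Pd-catalysed ketone α-arylation, and diazo transfer follows.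
- Ring C is closed last but one, by enantioselective carbenoid insertion into an O-methyl C–H bond; global desilylation under non-basic conditions ends the route.
- The only stereocentre, C3 (R), is set in the ring closure by the chiral dirhodium carboxylate. The (E)-olefin is bought with geranyl bromide.

Key step: step 6

Assumption: Rh2(S-PTTL)4 is taken to expose the carbenoid enantioface that leads to (3R). If the first experiment showed the opposite sense, Rh2(R-PTTL)4 would be used with no other change.

**Route**

Step 1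
Reactants: 1 4,6-dibromoresorcinol
Product: 2 1,5-dibromo-2,4-bis(triisopropylsilyloxy)benzene
Conditions: TIPSCl, imidazole, DMF, rt → 40 °C
Reagents that add atoms: triisopropylsilyl chloride, CC(C)[Si](Cl)(C(C)C)C(C)C
Why: Imidazole-promoted O-silylation of both phenols; the bulky silyl ethers should survive organolithium at low temperature, phosphate base and the carbenoid, and they put silicon, not an insertable C–H carbon, next to the ring B oxygen.

Step 2
Reactants: 2 1,5-dibromo-2,4-bis(triisopropylsilyloxy)benzene; 3 geranyl bromide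
Product: 6 1-bromo-5-[(2E)-3,7-dimethylocta-2,6-dien-1-yl]-2,4-bis(triisopropylsilyloxy)benzene, via aryllithium 4 (not isolated), via arylcopper 5 (not isolated)
Conditions: n-BuLi (1.05 equiv), THF, −78 °C; CuBr·SMe2, −78 → −40 °C; 3, −40 → 0 °C
Reagents that add atoms: n-butyllithium, [Li]CCCC (the lithium of 4); CuBr·SMe2, CSC.Br[Cu] (the copper of 5)
Why: Bromine–lithium exchange with one equivalent of n-BuLi takes one of the two equivalent bromides, and the derived arylcopper undergoes allylic substitution at the primary carbon of geranyl bromide with the (E)-olefin retained, while low temperature and the bulk of the silyl groups hold back oxygen-to-carbon silyl migration.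

Step 3
Reactants: 7 4-hydroxy-2-methoxyacetophenone
Product: 8 2-methoxy-4-(triisopropylsilyloxy)acetophenone
Conditions: TIPSCl, imidazole, DMF, rt
Reagents that add atoms: triisopropylsilyl chloride, CC(C)[Si](Cl)(C(C)C)C(C)C
Why: Standard imidazole-promoted O-silylation of the free phenol, which masks the acidic OH before the enolate chemistry and leaves the ortho methoxy group as the future C2.

Step 4
Reactants: 6 1-bromo-5-[(2E)-3,7-dimethylocta-2,6-dien-1-yl]-2,4-bis(triisopropylsilyloxy)benzene; 8 2-methoxy-4-(triisopropylsilyloxy)acetophenone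
Product: 9 2-[5-geranyl-2,4-bis(triisopropylsilyloxy)phenyl]-1-[2-methoxy-4-(triisopropylsilyloxy)phenyl]ethanone
Conditions: Pd2(dba)3 (2 mol %), XPhos (8 mol %), K3PO4, toluene, 90 °C, slight excess of 8
Reagents that add atoms: none
Why: Palladium-catalysed α-arylation of a methyl ketone enolate (Buchwald–Hartwig type): oxidative addition of the aryl bromide to zerovalent palladium bearing the bulky biaryl phosphine, enolate binding and reductive elimination form the benzylic C–C bond, with mono-arylation favoured by the hindered product and the weak phosphate base sparing the aryl silyl ethers.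

Step 5
Reactants: 9 2-[5-geranyl-2,4-bis(triisopropylsilyloxy)phenyl]-1-[2-methoxy-4-(triisopropylsilyloxy)phenyl]ethanone
Product: 10 2-diazo-2-[5-geranyl-2,4-bis(triisopropylsilyloxy)phenyl]-1-[2-methoxy-4-(triisopropylsilyloxy)phenyl]ethanone
Conditions: p-ABSA, DBU, anhydrous MeCN, 0 °C → rt
Reagents that add atoms: 4-acetamidobenzenesulfonyl azide (p-ABSA), CC(=O)Nc1ccc(cc1)S(=O)(=O)N=[N+]=[N-]
Why: Regitz diazo transfer: the methylene flanked by aryl and aroyl groups is acidic enough for DBU to form the enolate, which attacks the sulfonyl azide and expels the sulfonamide without prior formylation.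

Step 6
Reactants: 10 2-diazo-2-[5-geranyl-2,4-bis(triisopropylsilyloxy)phenyl]-1-[2-methoxy-4-(triisopropylsilyloxy)phenyl]ethanone
Product: 11 (3R)-5'-geranyl-2',4',7-tris(triisopropylsilyloxy)isoflavanone
Conditions: Rh2(S-PTTL)4 (1–2 mol %), 4 Å MS, toluene, −30 → 0 °C, slow addition of 10 at high dilution
Reagents that add atoms: none
Why: Proposed new method: Rh2(S-PTTL)4 should decompose 10 with loss of N2 to an electrophilic divalent-rhodium carbenoid at C3, stabilised by ring B as donor and the aroyl group as acceptor, which draws hydride-like electron density from an O-methyl C–H bond of the ring A ether in a concerted, asynchronous three-centre transition state that forms C2–C3 and C3–H together. The closest known reaction types are dirhodium-catalysed insertion of 2-alkoxyaryl α-diazo ketones into ether O–CH2R bonds to give chroman-4-ones and enantioselective insertion of aryl donor/acceptor carbenoids into methyl ether C–H bonds; their combination on an α-aryl α-diazo ketone with a primary aryl methyl ether C–H bond is untested. Ring C closes as a 1,6-insertion giving the six-membered ring O1–C2–C3–C4–C4a–C8a, the C4 carbonyl and ring A holding the methoxy group within reach of the carbenoid. The single new stereocentre C3 is the carbenoid carbon itself, and its configuration is fixed by which enantioface of the rhodium-bound carbon meets the methyl group inside the chiral pocket of the four N-phthaloyl tert-leucinate ligands. The step needs chemoselectivity for the O–CH3 bond over oxonium ylide formation with 1,2-methyl shift (the aryl ether oxygen is a weak nucleophile, ylide formation is reversible and methyl migrates poorly), over silyl C–H insertion (ring B offers silicon at the 1,5-position and only shielded, unactivated isopropyl C–H bonds beyond it) and over the geranyl olefins (the meta-placed chain cannot reach, and slow addition at high dilution suppresses intermolecular cyclopropanation). The product is kept away from base so that the enolisable C3 centre is not eroded.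

Step 7
Reactants: 11 (3R)-5'-geranyl-2',4',7-tris(triisopropylsilyloxy)isoflavanone
Product: 12 (3R)-5'-geranyl-2',4',7-trihydroxyisoflavanone
Conditions: Et3N·3HF (excess), MeCN–THF, 0 °C → rt; neutral work-up
Reagents that add atoms: none
Why: Fluoride-driven cleavage of the three aryl silyl ethers in a mildly acidic amine–HF medium, which avoids the enolate of the α-aryl ketone and so should keep C3 configured, and is too weakly acidic to cyclise the 4'-phenol onto the geranyl olefin.

**Compound list**

1 | 4,6-dibromoresorcinol (4,6-dibromobenzene-1,3-diol) | Oc1cc(O)c(Br)cc1Br | starting material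
2 | 1,5-dibromo-2,4-bis(triisopropylsilyloxy)benzene | Brc1cc(Br)c(O[Si](C(C)C)(C(C)C)C(C)C)cc1O[Si](C(C)C)(C(C)C)C(C)C | intermediate
3 | geranyl bromide, (2E)-1-bromo-3,7-dimethylocta-2,6-diene | CC(C)=CCC/C(C)=C/CBr | starting material
4 | [5-bromo-2,4-bis(triisopropylsilyloxy)phenyl]lithium | [Li]c1cc(Br)c(O[Si](C(C)C)(C(C)C)C(C)C)cc1O[Si](C(C)C)(C(C)C)C(C)C | intermediate
5 | [5-bromo-2,4-bis(triisopropylsilyloxy)phenyl]copper | [Cu]c1cc(Br)c(O[Si](C(C)C)(C(C)C)C(C)C)cc1O[Si](C(C)C)(C(C)C)C(C)C | intermediate
6 | 1-bromo-5-[(2E)-3,7-dimethylocta-2,6-dien-1-yl]-2,4-bis(triisopropylsilyloxy)benzene | CC(C)=CCC/C(C)=C/Cc1cc(Br)c(O[Si](C(C)C)(C(C)C)C(C)C)cc1O[Si](C(C)C)(C(C)C)C(C)C | intermediate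
7 | 4-hydroxy-2-methoxyacetophenone | CC(=O)c1ccc(O)cc1OC | starting material
8 | 2-methoxy-4-(triisopropylsilyloxy)acetophenone | CC(=O)c1ccc(O[Si](C(C)C)(C(C)C)C(C)C)cc1OC | intermediate
9 | 2-[5-geranyl-2,4-bis(triisopropylsilyloxy)phenyl]-1-[2-methoxy-4-(triisopropylsilyloxy)phenyl]ethanone | CC(C)=CCC/C(C)=C/Cc1cc(CC(=O)c2ccc(O[Si](C(C)C)(C(C)C)C(C)C)cc2OC)c(O[Si](C(C)C)(C(C)C)C(C)C)cc1O[Si](C(C)C)(C(C)C)C(C)C | intermediate
10 | 2-diazo-2-[5-geranyl-2,4-bis(triisopropylsilyloxy)phenyl]-1-[2-methoxy-4-(triisopropylsilyloxy)phenyl]ethanone | CC(C)=CCC/C(C)=C/Cc1cc(C(=[N+]=[N-])C(=O)c2ccc(O[Si](C(C)C)(C(C)C)C(C)C)cc2OC)c(O[Si](C(C)C)(C(C)C)C(C)C)cc1O[Si](C(C)C)(C(C)C)C(C)C | intermediate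
11 | (3R)-5'-geranyl-2',4',7-tris(triisopropylsilyloxy)isoflavanone | CC(C)=CCC/C(C)=C/Cc1cc([C@@H]2COc3cc(O[Si](C(C)C)(C(C)C)C(C)C)ccc3C2=O)c(O[Si](C(C)C)(C(C)C)C(C)C)cc1O[Si](C(C)C)(C(C)C)C(C)C | intermediate
12 | (3R)-5'-geranyl-2',4',7-trihydroxyisoflavanone (CNP0142504.1) | CC(C)=CCC/C(C)=C/Cc1cc([C@@H]2COc3cc(O)ccc3C2=O)c(O)cc1O | target

**Step count**

Total: 7 steps. Longest linear sequence: 6 steps (steps 1, 2, 4, 5, 6, 7).

**Steps most likely to fail**

Step 6 (proposed new method). The carbenoid may be diverted into an oxonium ylide at the methoxy oxygen followed by 1,2-methyl migration, may insert into an isopropyl C–H bond of the neighbouring silyl group, or may insert with poor enantioface selectivity. The fallback leaves carbene chemistry and sets out from bromide 6. Commercial 7-hydroxychroman-4-one F1 is silylated (TIPSCl, imidazole, DMF) to 7-(triisopropylsilyloxy)chroman-4-one F2, which already holds ring C. Pd-catalysed α-arylation of F2 with 6 (Pd2(dba)3, XPhos, K3PO4, toluene) should give the racemic isoflavanone F3. Asymmetric transfer hydrogenation under dynamic kinetic resolution follows, with RuCl(p-cymene)[(R,R)-TsDPEN] and HCO2H/Et3N; C3 epimerises through the enol while one enantiomer is reduced, which should give the cis-(3R,4R)-isoflavan-4-ol F4. Oxidation of the benzylic alcohol with Dess–Martin periodinane in CH2Cl2 comes back to the route at 11.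

Step 4. Oxidative addition at the electron-rich C–Br bond flanked by a silyloxy group may be slow, aryl silyl groups may be lost to the hot base, or over-arylation may occur. The fallback makes ring B the nucleophile at low temperature and sets out from bromide 6. Bromine–lithium exchange (n-BuLi, THF, −78 °C) gives the aryllithium F5, which is opened onto ethylene oxide in the presence of BF3·OEt2 to give the 2-arylethanol F6. Dess–Martin oxidation gives the arylacetaldehyde F7. In parallel, commercial 4-bromo-3-methoxyphenol F8 is silylated to (4-bromo-3-methoxyphenoxy)triisopropylsilane F9 and converted with magnesium in THF into the Grignard reagent F10. Addition of F10 to F7 at −78 °C gives the racemic 1,2-diarylethanol F11, and a second Dess–Martin oxidation comes back to the route at deoxybenzoin 9.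

Step 2. The silyl group may migrate from oxygen to the lithiated carbon, double exchange may occur, or allylic substitution may take place at the tertiary terminus of the geranyl unit. The fallback does the organometallic step on acetal-protected material and sets out from 1. MOMCl and iPr2NEt in CH2Cl2 give 1,5-dibromo-2,4-bis(methoxymethoxy)benzene F12. Mono bromine–lithium exchange (n-BuLi, THF, −78 °C) gives the chelation-stabilised aryllithium F13, which carries no migrating silyl group. CuBr·SMe2 gives the arylcopper F14, and geranyl bromide 3 gives 1-bromo-5-geranyl-2,4-bis(methoxymethoxy)benzene F15. Mild acidic methanolysis (HCl in MeOH, rt) frees 4-bromo-6-geranylresorcinol F16, and TIPSCl with imidazole in DMF comes back to the route at 6.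

**Further compounds**

F1 | step 6 | 7-hydroxychroman-4-one (purchased) | O=C1CCOc2cc(O)ccc12
F2 | step 6 | 7-(triisopropylsilyloxy)chroman-4-one | O=C1CCOc2cc(O[Si](C(C)C)(C(C)C)C(C)C)ccc12
F3 | step 6 | racemic 5'-geranyl-2',4',7-tris(triisopropylsilyloxy)isoflavanone | CC(C)=CCC/C(C)=C/Cc1cc(C2COc3cc(O[Si](C(C)C)(C(C)C)C(C)C)ccc3C2=O)c(O[Si](C(C)C)(C(C)C)C(C)C)cc1O[Si](C(C)C)(C(C)C)C(C)C
F4 | step 6 | (3R,4R)-cis-5'-geranyl-2',4',7-tris(triisopropylsilyloxy)isoflavan-4-ol | CC(C)=CCC/C(C)=C/Cc1cc([C@@H]2COc3cc(O[Si](C(C)C)(C(C)C)C(C)C)ccc3[C@@H]2O)c(O[Si](C(C)C)(C(C)C)C(C)C)cc1O[Si](C(C)C)(C(C)C)C(C)C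
F5 | step 4 | [5-geranyl-2,4-bis(triisopropylsilyloxy)phenyl]lithium | CC(C)=CCC/C(C)=C/Cc1cc([Li])c(O[Si](C(C)C)(C(C)C)C(C)C)cc1O[Si](C(C)C)(C(C)C)C(C)C
F6 | step 4 | 2-[5-geranyl-2,4-bis(triisopropylsilyloxy)phenyl]ethanol | CC(C)=CCC/C(C)=C/Cc1cc(CCO)c(O[Si](C(C)C)(C(C)C)C(C)C)cc1O[Si](C(C)C)(C(C)C)C(C)C
F7 | step 4 | 2-[5-geranyl-2,4-bis(triisopropylsilyloxy)phenyl]acetaldehyde | CC(C)=CCC/C(C)=C/Cc1cc(CC=O)c(O[Si](C(C)C)(C(C)C)C(C)C)cc1O[Si](C(C)C)(C(C)C)C(C)C
F8 | step 4 | 4-bromo-3-methoxyphenol (purchased) | COc1cc(O)ccc1Br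
F9 | step 4 | (4-bromo-3-methoxyphenoxy)triisopropylsilane | COc1cc(O[Si](C(C)C)(C(C)C)C(C)C)ccc1Br
F10 | step 4 | [2-methoxy-4-(triisopropylsilyloxy)phenyl]magnesium bromide | COc1cc(O[Si](C(C)C)(C(C)C)C(C)C)ccc1[Mg]Br
F11 | step 4 | racemic 2-[5-geranyl-2,4-bis(triisopropylsilyloxy)phenyl]-1-[2-methoxy-4-(triisopropylsilyloxy)phenyl]ethanol | CC(C)=CCC/C(C)=C/Cc1cc(CC(O)c2ccc(O[Si](C(C)C)(C(C)C)C(C)C)cc2OC)c(O[Si](C(C)C)(C(C)C)C(C)C)cc1O[Si](C(C)C)(C(C)C)C(C)C
F12 | step 2 | 1,5-dibromo-2,4-bis(methoxymethoxy)benzene | COCOc1cc(OCOC)c(Br)cc1Br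
F13 | step 2 | [5-bromo-2,4-bis(methoxymethoxy)phenyl]lithium | [Li]c1cc(Br)c(OCOC)cc1OCOC
F14 | step 2 | [5-bromo-2,4-bis(methoxymethoxy)phenyl]copper | [Cu]c1cc(Br)c(OCOC)cc1OCOC
F15 | step 2 | 1-bromo-5-[(2E)-3,7-dimethylocta-2,6-dien-1-yl]-2,4-bis(methoxymethoxy)benzene | CC(C)=CCC/C(C)=C/Cc1cc(Br)c(OCOC)cc1OCOC
F16 | step 2 | 4-bromo-6-[(2E)-3,7-dimethylocta-2,6-dien-1-yl]benzene-1,3-diol | CC(C)=CCC/C(C)=C/Cc1cc(Br)c(O)cc1O
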